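The route rests on cutting the aryl ether bond O1–C7a of the dihydrofuran ring. The key step exploits the fact that this bond sits on ring A (the benzo ring) ortho to C3a, the carbon that carries C3. An open-chain alcohol in which C2 and C3 already have their final configurations, set together by an Evans syn aldol, is therefore closed by a copper-catalysed 5-exo O-arylation of the benzylic hydroxyl onto an ortho C–Br bond, touching neither stereocentre. C5, para to O1, carries a chloride that copper ignores and that later receives the (E)-hydroxypropenyl chain. The precursor is a mono-silylated 2-(2-bromo-5-chlorophenyl)-1-(3,4,5-trimethoxyphenyl)propane-1,3-diol.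

Key step: step 5

Remark: atom numbers are those of the 2,3-dihydro-1-benzofuran core of the target (O1, C2, C3, C3a, C4 to C7, C7a); compounds 1, 2, 5 and 11 are assumed to be purchasable.

Step 1
Reactants: 1 2-(2-bromo-5-chlorophenyl)acetic acid; 2 (R)-4-benzyl-1,3-oxazolidin-2-one
Product: 4 (R)-4-benzyl-3-[2-(2-bromo-5-chlorophenyl)acetyl]-1,3-oxazolidin-2-one, via mixed pivalic anhydride 3 (not isolated)
Conditions: PivCl, Et3N, THF, −20 °C; then 2, LiCl, −20 °C to rt
Reagents that add atoms: none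
Why: Mixed-anhydride N-acylation of an oxazolidinone under LiCl/Et3N activation: the auxiliary nitrogen should attack the unhindered arylacetyl carbonyl of 3 rather than the pivaloyl carbonyl, and no stereocentre is formed or touched.

Step 2
Reactants: 4 (R)-4-benzyl-3-[2-(2-bromo-5-chlorophenyl)acetyl]-1,3-oxazolidin-2-one; 5 3,4,5-trimethoxybenzaldehyde
Product: 7 (R)-4-benzyl-3-[(2R,3R)-2-(2-bromo-5-chlorophenyl)-3-hydroxy-3-(3,4,5-trimethoxyphenyl)propanoyl]-1,3-oxazolidin-2-one, via Z-dibutylboron enolate 6 (not isolated)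
Conditions: Bu2BOTf, i-Pr2NEt, CH2Cl2, −78 to 0 °C; then 5, −78 to 0 °C; pH 7 buffer, MeOH, 30% H2O2, 0 °C
Reagents that add atoms: none
Why: Evans syn aldol reaction: soft enolisation gives the Z-boron enolate 6, which should add to 5 through a chair Zimmerman–Traxler transition state on the enolate face away from the benzyl group of the (R)-auxiliary, so that C2 (R) and C3 (R) of the acyl chain are set together in the syn relation that later becomes trans across C2–C3 of the dihydrofuran.

Step 3
Reactants: 7 (R)-4-benzyl-3-[(2R,3R)-2-(2-bromo-5-chlorophenyl)-3-hydroxy-3-(3,4,5-trimethoxyphenyl)propanoyl]-1,3-oxazolidin-2-one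
Product: 8 (1R,2S)-2-(2-bromo-5-chlorophenyl)-1-(3,4,5-trimethoxyphenyl)propane-1,3-diol
Conditions: LiBH4, MeOH (1 equiv), THF, 0 °C
Reagents that add atoms: none
Why: Reductive removal of the auxiliary by LiBH4 (hydride addition to the exocyclic imide carbonyl, then reduction of the released aldehyde) should leave both stereocentres and both aryl halides untouched and return 2; the descriptor of the aryl-bearing carbon changes from R to S only because the priorities change.

Step 4
Reactants: 8 (1R,2S)-2-(2-bromo-5-chlorophenyl)-1-(3,4,5-trimethoxyphenyl)propane-1,3-diol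
Product: 9 (1R,2S)-2-(2-bromo-5-chlorophenyl)-3-{[tri(propan-2-yl)silyl]oxy}-1-(3,4,5-trimethoxyphenyl)propan-1-ol
Conditions: TIPSCl, imidazole, DMF, 0 °C to rt
Reagents that add atoms: triisopropylsilyl chloride, CC(C)[Si](Cl)(C(C)C)C(C)C
Why: Sterically controlled silylation: the bulky silyl chloride should react only with the primary hydroxyl and leave the hindered benzylic one free, and the triisopropylsilyl group is chosen because it resists oxygen-to-oxygen migration under the basic conditions of step 5; no stereocentre is touched.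

Step 5
Reactants: 9 (1R,2S)-2-(2-bromo-5-chlorophenyl)-3-{[tri(propan-2-yl)silyl]oxy}-1-(3,4,5-trimethoxyphenyl)propan-1-ol
Product: 10 (2R,3S)-5-chloro-3-({[tri(propan-2-yl)silyl]oxy}methyl)-2-(3,4,5-trimethoxyphenyl)-2,3-dihydro-1-benzofuran
Conditions: CuI (10 mol %), 3,4,7,8-tetramethyl-1,10-phenanthroline (20 mol %), Cs2CO3, toluene, 110 °C, argon
Reagents that add atoms: none
Why: Cs2CO3 deprotonates the benzylic hydroxyl of 9 (the future O1), the alkoxide binds the phenanthroline-ligated monovalent copper centre, the ortho C–Br bond adds to give a six-membered aryl alkoxide of trivalent copper, and C–O reductive elimination forms the O1–C7a bond and returns monovalent copper. The closest known reaction type is the intramolecular Ullmann-type O-arylation of 2-(2-bromophenyl)ethanols to 2,3-dihydrobenzofurans. The dihydrofuran ring closes in a 5-exo mode, the oxygen being delivered through the tether C2–C3–C3a to the ring A carbon ortho to C3a. No stereocentre is made: C2 and C3 come unchanged from the aldol because no bond to either is broken, so the (1R,2S) syn pattern of 9 becomes the trans-(2R,3S) ring. The step needs three selectivities, each secured by the substrate: only the ortho bromide reacts because the C5 chloride is inert to copper at this temperature, only the benzylic oxygen can close because the primary one is silylated, and the 5-exo closure should outrun intermolecular coupling. Ketone formation is not expected, since copper alkoxides show little tendency to β-hydride elimination under argon.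

Step 6
Reactants: 10 (2R,3S)-5-chloro-3-({[tri(propan-2-yl)silyl]oxy}methyl)-2-(3,4,5-trimethoxyphenyl)-2,3-dihydro-1-benzofuran; 11 (E)-tert-butyldimethyl{[3-(4,4,5,5-tetramethyl-1,3,2-dioxaborolan-2-yl)prop-2-en-1-yl]oxy}silane
Product: 12 tert-butyl({(E)-3-[(2R,3S)-3-({[tri(propan-2-yl)silyl]oxy}methyl)-2-(3,4,5-trimethoxyphenyl)-2,3-dihydro-1-benzofuran-5-yl]prop-2-en-1-yl}oxy)dimethylsilane
Conditions: Pd(OAc)2 (5 mol %), SPhos (10 mol %), K3PO4, toluene/H2O, 90 °C
Reagents that add atoms: none
Why: Suzuki–Miyaura coupling: the electron-rich biarylphosphine should let zerovalent palladium insert into the deactivated C5–Cl bond, and transmetalation and reductive elimination proceed with retention of the E geometry of 11; the stereocentres and both silyl ethers are spectators.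

Step 7
Reactants: 12 tert-butyl({(E)-3-[(2R,3S)-3-({[tri(propan-2-yl)silyl]oxy}methyl)-2-(3,4,5-trimethoxyphenyl)-2,3-dihydro-1-benzofuran-5-yl]prop-2-en-1-yl}oxy)dimethylsilane
Product: 13 (E)-3-[(2R,3S)-3-(hydroxymethyl)-2-(3,4,5-trimethoxyphenyl)-2,3-dihydro-1-benzofuran-5-yl]prop-2-en-1-ol
Conditions: Bu4NF (3 equiv), THF, 0 °C to rt; H2O work-up
Reagents that add atoms: none
Why: Fluoride-mediated desilylation (formation of strong Si–F bonds) should remove both silyl ethers in one operation under non-acidic conditions that spare the ionisable benzylic C2–O1 bond and the cinnamyl alcohol; no stereocentre is touched.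

Compound list
1 | 2-(2-bromo-5-chlorophenyl)acetic acid | OC(=O)Cc1cc(Cl)ccc1Br | starting material
2 | (R)-4-benzyl-1,3-oxazolidin-2-one | O=C1N[C@H](Cc2ccccc2)CO1 | starting material
3 | 2-(2-bromo-5-chlorophenyl)acetic pivalic anhydride (not isolated) | CC(C)(C)C(=O)OC(=O)Cc1cc(Cl)ccc1Br | intermediate
4 | (R)-4-benzyl-3-[2-(2-bromo-5-chlorophenyl)acetyl]-1,3-oxazolidin-2-one | O=C(Cc1cc(Cl)ccc1Br)N1[C@H](Cc2ccccc2)COC1=O | intermediate
5 | 3,4,5-trimethoxybenzaldehyde | COc1cc(C=O)cc(OC)c1OC | starting material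
6 | Z-dibutylboron enolate of 4 (not isolated) | CCCCB(CCCC)O/C(=C\c1cc(Cl)ccc1Br)N1[C@H](Cc2ccccc2)COC1=O | intermediate
7 | (R)-4-benzyl-3-[(2R,3R)-2-(2-bromo-5-chlorophenyl)-3-hydroxy-3-(3,4,5-trimethoxyphenyl)propanoyl]-1,3-oxazolidin-2-one | COc1cc([C@H](O)[C@H](C(=O)N2[C@H](Cc3ccccc3)COC2=O)c2cc(Cl)ccc2Br)cc(OC)c1OC | intermediate
8 | (1R,2S)-2-(2-bromo-5-chlorophenyl)-1-(3,4,5-trimethoxyphenyl)propane-1,3-diol | COc1cc([C@H](O)[C@H](CO)c2cc(Cl)ccc2Br)cc(OC)c1OC | intermediate
9 | (1R,2S)-2-(2-bromo-5-chlorophenyl)-3-{[tri(propan-2-yl)silyl]oxy}-1-(3,4,5-trimethoxyphenyl)propan-1-ol | COc1cc([C@H](O)[C@H](CO[Si](C(C)C)(C(C)C)C(C)C)c2cc(Cl)ccc2Br)cc(OC)c1OC | intermediate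
10 | (2R,3S)-5-chloro-3-({[tri(propan-2-yl)silyl]oxy}methyl)-2-(3,4,5-trimethoxyphenyl)-2,3-dihydro-1-benzofuran | COc1cc([C@@H]2Oc3ccc(Cl)cc3[C@H]2CO[Si](C(C)C)(C(C)C)C(C)C)cc(OC)c1OC | intermediate
11 | (E)-tert-butyldimethyl{[3-(4,4,5,5-tetramethyl-1,3,2-dioxaborolan-2-yl)prop-2-en-1-yl]oxy}silane | CC(C)(C)[Si](C)(C)OC/C=C/B1OC(C)(C)C(C)(C)O1 | starting material
12 | tert-butyl({(E)-3-[(2R,3S)-3-({[tri(propan-2-yl)silyl]oxy}methyl)-2-(3,4,5-trimethoxyphenyl)-2,3-dihydro-1-benzofuran-5-yl]prop-2-en-1-yl}oxy)dimethylsilane | COc1cc([C@@H]2Oc3ccc(/C=C/CO[Si](C)(C)C(C)(C)C)cc3[C@H]2CO[Si](C(C)C)(C(C)C)C(C)C)cc(OC)c1OC | intermediate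
13 | (E)-3-[(2R,3S)-3-(hydroxymethyl)-2-(3,4,5-trimethoxyphenyl)-2,3-dihydro-1-benzofuran-5-yl]prop-2-en-1-ol | COc1cc([C@@H]2Oc3ccc(/C=C/CO)cc3[C@H]2CO)cc(OC)c1OC | target

Total step count: 7. Longest linear sequence: 7 steps (1 → 4 → 7 → 8 → 9 → 10 → 12 → 13).

Steps most likely to fail

Step 5. Reductive elimination from the hindered secondary copper alkoxide may be too slow, so that hydrodebromination, oxidation of the benzylic carbinol or migration of the silyl group to the benzylic oxygen competes. The fallback sets out from compounds 2 and 5 and comes back at compound 12; it closes the same O1–C7a bond without a metal, by nucleophilic aromatic substitution of fluoride. 2-(5-Bromo-2-fluorophenyl)acetic acid F1 would be taken through the operations of steps 1 to 4: its mixed pivalic anhydride F2 (not isolated) acylates 2 to give the imide F3, the Z-dibutylboron enolate F4 (not isolated) adds to 5 to give the syn aldol adduct F5, LiBH4 gives the diol F6, and TIPSCl gives the silyl ether F7. KN(SiMe3)2 with 18-crown-6 in THF (0 to 60 °C) should then convert the benzylic hydroxyl into a potassium alkoxide that displaces the ortho fluoride, activated by the para bromine, in a 5-exo closure to the 5-bromo dihydrobenzofuran F8. Suzuki–Miyaura coupling of its C5–Br bond with 11 (Pd(dppf)Cl2, K2CO3, dioxane/H2O, 80 °C) returns to 12.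

Step 6. Insertion of zerovalent palladium into the electron-rich C5–Cl bond may be slower than protodeboronation of the alkenylboronate 11. The fallback sets out from compound 10 and comes back at compound 13. A Mizoroki–Heck reaction with ethyl acrylate (Pd2(dba)3, P(t-Bu)3, Cy2NMe, dioxane, 110 °C), whose olefin partner tolerates forcing conditions, should give the E cinnamate F9; i-Bu2AlH (CH2Cl2, −78 °C) reduces the ester to the allylic alcohol F10, and Bu4NF removes the remaining silyl group to give 13.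

Step 2. Addition of the hindered ortho-bromoaryl enolate to the electron-rich, weakly electrophilic aldehyde may be slow and reversible, with retro-aldol equilibration eroding conversion and the syn selectivity. The fallback sets out from compound 1 and comes back at compound 8. Acid 1 is coupled (DCC, DMAP, CH2Cl2) with (R)-4-benzyl-1,3-thiazolidine-2-thione F11 to the N-acyl thiazolidinethione F12. Its chlorotitanium Z-enolate F13 (not isolated; TiCl4, i-Pr2NEt, N-methylpyrrolidinone, CH2Cl2, −78 to 0 °C), more nucleophilic than the boron enolate, should add to 5 in the same facial sense to give the syn adduct F14. NaBH4 (THF/EtOH, 0 °C) cleaves the labile thioimide directly to diol 8 with release of F11.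

Further compounds
F1 | step 5 | 2-(5-bromo-2-fluorophenyl)acetic acid | OC(=O)Cc1cc(Br)ccc1F
F2 | step 5 | 2-(5-bromo-2-fluorophenyl)acetic pivalic anhydride (not isolated) | CC(C)(C)C(=O)OC(=O)Cc1cc(Br)ccc1F
F3 | step 5 | (R)-4-benzyl-3-[2-(5-bromo-2-fluorophenyl)acetyl]-1,3-oxazolidin-2-one | O=C(Cc1cc(Br)ccc1F)N1[C@H](Cc2ccccc2)COC1=O
F4 | step 5 | Z-dibutylboron enolate of F3 (not isolated) | CCCCB(CCCC)O/C(=C\c1cc(Br)ccc1F)N1[C@H](Cc2ccccc2)COC1=O
F5 | step 5 | (R)-4-benzyl-3-[(2R,3R)-2-(5-bromo-2-fluorophenyl)-3-hydroxy-3-(3,4,5-trimethoxyphenyl)propanoyl]-1,3-oxazolidin-2-one | COc1cc([C@H](O)[C@H](C(=O)N2[C@H](Cc3ccccc3)COC2=O)c2cc(Br)ccc2F)cc(OC)c1OC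
F6 | step 5 | (1R,2S)-2-(5-bromo-2-fluorophenyl)-1-(3,4,5-trimethoxyphenyl)propane-1,3-diol | COc1cc([C@H](O)[C@H](CO)c2cc(Br)ccc2F)cc(OC)c1OC
F7 | step 5 | (1R,2S)-2-(5-bromo-2-fluorophenyl)-3-{[tri(propan-2-yl)silyl]oxy}-1-(3,4,5-trimethoxyphenyl)propan-1-ol | COc1cc([C@H](O)[C@H](CO[Si](C(C)C)(C(C)C)C(C)C)c2cc(Br)ccc2F)cc(OC)c1OC
F8 | step 5 | (2R,3S)-5-bromo-3-({[tri(propan-2-yl)silyl]oxy}methyl)-2-(3,4,5-trimethoxyphenyl)-2,3-dihydro-1-benzofuran | COc1cc([C@@H]2Oc3ccc(Br)cc3[C@H]2CO[Si](C(C)C)(C(C)C)C(C)C)cc(OC)c1OC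
F9 | step 6 | ethyl (E)-3-[(2R,3S)-3-({[tri(propan-2-yl)silyl]oxy}methyl)-2-(3,4,5-trimethoxyphenyl)-2,3-dihydro-1-benzofuran-5-yl]prop-2-enoate | COc1cc([C@@H]2Oc3ccc(/C=C/C(=O)OCC)cc3[C@H]2CO[Si](C(C)C)(C(C)C)C(C)C)cc(OC)c1OC
F10 | step 6 | (E)-3-[(2R,3S)-3-({[tri(propan-2-yl)silyl]oxy}methyl)-2-(3,4,5-trimethoxyphenyl)-2,3-dihydro-1-benzofuran-5-yl]prop-2-en-1-ol | COc1cc([C@@H]2Oc3ccc(/C=C/CO)cc3[C@H]2CO[Si](C(C)C)(C(C)C)C(C)C)cc(OC)c1OC
F11 | step 2 | (R)-4-benzyl-1,3-thiazolidine-2-thione | S=C1N[C@H](Cc2ccccc2)CS1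
F12 | step 2 | 1-[(R)-4-benzyl-2-thioxo-1,3-thiazolidin-3-yl]-2-(2-bromo-5-chlorophenyl)ethan-1-one | O=C(Cc1cc(Cl)ccc1Br)N1[C@H](Cc2ccccc2)CSC1=S
F13 | step 2 | chlorotitanium Z-enolate of F12 (not isolated) | Cl[Ti](Cl)(Cl)O/C(=C\c1cc(Cl)ccc1Br)N1[C@H](Cc2ccccc2)CSC1=S
F14 | step 2 | (2R,3R)-1-[(R)-4-benzyl-2-thioxo-1,3-thiazolidin-3-yl]-2-(2-bromo-5-chlorophenyl)-3-hydroxy-3-(3,4,5-trimethoxyphenyl)propan-1-one | COc1cc([C@H](O)[C@H](C(=O)N2[C@H](Cc3ccccc3)CSC2=S)c2cc(Cl)ccc2Br)cc(OC)c1OC
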